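**Plan**

- The retrosynthesis first cuts the depside ester bond between the ring A carbonyl and O-4 of ring B, then the O-methyl and O-benzyl bonds, so that both rings derive from one resorcylate, benzyl 2,4-dihydroxy-6-pentylbenzoate.
- The enabling feature: each ring carries the carboxyl carbon on C1, oxygen on C2 and C4 and pentyl on C6, so it is the dehydro form of a 6-pentylcyclohexane-2,4-dione-1-carboxylate. Cutting C1–C6 and C2–C3 leaves a malonate (carboxyl carbon, C1, C2) and non-3-en-2-one (C3 to C6 plus pentyl).
- Forward, the carbocycle is closed once by Michael–Dieckmann annulation and aromatised, and the resorcylate is divided into two portions. One portion is 4-O-benzylated, 2-O-methylated and saponified to the ring A acid.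
- The ring A acid is esterified onto the free 4-hydroxyl of the second portion (ring B), the chelated 2-hydroxyl is then methylated, and a single hydrogenolysis frees the phenol and the carboxylic acid.
- The target has no stereocentre. The two centres of the cyclohexenone (trans, racemic) are transient and disappear on aromatisation.

Key step: step 1

Assumption: sodium benzyloxide is used as its commercial solution in benzyl alcohol, so the alkoxide matches the ester groups and transesterification changes nothing.

**Step 1**
Reactants: 1 dibenzyl malonate; 2 (E)-non-3-en-2-one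
Product: 4 benzyl (1RS,6SR)-2-hydroxy-4-oxo-6-pentylcyclohex-2-ene-1-carboxylate, via dibenzyl 2-(2-oxononan-4-yl)malonate 3 (not isolated)
Conditions: NaOCH2Ph (1.1 equiv, solution in BnOH), THF, 0 °C to rt, then 65 °C; cold aq. HCl
Reagents that add atoms: none
Why: Benzyloxide deprotonates 1, and the malonate anion adds in a Michael sense to C4 of enone 2 (the pentyl-bearing β-carbon), forming the bond that becomes C1–C6 and giving 3 as its enolate. Proton transfer to the methyl ketone enolate is followed by Dieckmann (intramolecular Claisen) attack on one benzyl ester, which forms C2–C3 and closes the carbocycle in a 6-(enolendo)-exo-trig mode with loss of benzyloxide. The closest known reaction type is the base-mediated annulation of dialkyl malonates with alk-3-en-2-ones to 6-alkylcyclohexane-2,4-dione-1-carboxylates (dihydroresorcylates). Of the two new stereocentres, C6 is set without control in the conjugate addition (racemate), while C1, acidic between the ester and the enolised ketone, should equilibrate to the trans arrangement with ester and pentyl pseudo-equatorial; both are erased in step 2. The step needs 1,4- rather than 1,2-addition and Claisen closure from the methyl rather than the C3 enolate: the soft, stabilised malonate anion adds reversibly at the carbonyl but productively at the β-carbon, only the methyl enolate can reach an ester through a six-membered transition state, and deprotonation of the product dione (a vinylogous acid) by the released benzyloxide pulls every equilibrium forward. Matching the alkoxide to the benzyl esters keeps the ester group unchanged.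

**Step 2**
Reactants: 4 benzyl (1RS,6SR)-2-hydroxy-4-oxo-6-pentylcyclohex-2-ene-1-carboxylate
Product: 6 benzyl 2,4-dihydroxy-6-pentylbenzoate, via benzyl trans-3-bromo-2-hydroxy-4-oxo-6-pentylcyclohex-2-ene-1-carboxylate 5 (not isolated)
Conditions: Br2 (1.0 equiv), DMF, 0 °C, then 70 °C
Reagents that add atoms: none
Why: Electrophilic bromination of the dione enol at C3 gives 5, which on warming in DMF should lose HBr (after acid-mediated transposition of bromine to an enolisable α-position) and tautomerise to the resorcinol; this halogenation–dehydrohalogenation aromatisation is the standard one for 6-alkyldihydroresorcylates, and one equivalent of bromine at moderate temperature is chosen so that neither nuclear bromination nor acidolysis of the benzyl ester should intervene.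

**Step 3**
Reactants: 6 benzyl 2,4-dihydroxy-6-pentylbenzoate (first portion)
Product: 7 benzyl 4-benzyloxy-2-hydroxy-6-pentylbenzoate
Conditions: BnBr (1.05 equiv), K2CO3, acetone, reflux
Reagents that add atoms: benzyl bromide, BrCc1ccccc1
Why: Williamson etherification; the 2-hydroxyl is held in a hydrogen bond to the ester carbonyl and flanked by the ester, so the more acidic, unhindered 4-hydroxyl should be alkylated selectively by one equivalent of benzyl bromide.

**Step 4**
Reactants: 7 benzyl 4-benzyloxy-2-hydroxy-6-pentylbenzoate
Product: 8 benzyl 4-benzyloxy-2-methoxy-6-pentylbenzoate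
Conditions: MeI (excess), K2CO3, DMF, 40 °C
Reagents that add atoms: iodomethane, CI
Why: Williamson methylation under more forcing conditions (excess iodomethane, polar aprotic solvent) should alkylate the chelated 2-hydroxyl, the only acidic site left, while the di-ortho-substituted benzyl ester is inert to carbonate.

**Step 5**
Reactants: 8 benzyl 4-benzyloxy-2-methoxy-6-pentylbenzoate
Product: 9 4-benzyloxy-2-methoxy-6-pentylbenzoic acid
Conditions: KOH, aq. DMSO, 90 °C; then cold dilute HCl to pH 3
Reagents that add atoms: potassium hydroxide (hydroxide oxygen), [K+].[OH-]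
Why: Saponification with poorly solvated hydroxide in aqueous DMSO is the established way to cleave di-ortho-substituted benzoates; the benzyl and methyl aryl ethers are inert to base, and cold acidification should avoid decarboxylation of the electron-rich acid.

**Step 6**
Reactants: 9 4-benzyloxy-2-methoxy-6-pentylbenzoic acid; 6 benzyl 2,4-dihydroxy-6-pentylbenzoate (second portion)
Product: 11 benzyl 4-[(4-benzyloxy-2-methoxy-6-pentylbenzoyl)oxy]-2-hydroxy-6-pentylbenzoate, via 4-benzyloxy-2-methoxy-6-pentylbenzoic trifluoroacetic anhydride 10 (not isolated)
Conditions: (CF3CO)2O, toluene, rt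
Reagents that add atoms: none
Why: Esterification through the mixed trifluoroacetic anhydride, a source of the stabilised 2,4-dialkoxy-6-alkylbenzoyl cation and the established activation for hindered depside esters; only the free 4-hydroxyl of 6 should be acylated, because the 2-hydroxyl is chelated to the ester and sterically screened.

**Step 7**
Reactants: 11 benzyl 4-[(4-benzyloxy-2-methoxy-6-pentylbenzoyl)oxy]-2-hydroxy-6-pentylbenzoate
Product: 12 benzyl 4-[(4-benzyloxy-2-methoxy-6-pentylbenzoyl)oxy]-2-methoxy-6-pentylbenzoate
Conditions: MeI (excess), anhydrous K2CO3, DMF, rt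
Reagents that add atoms: iodomethane, CI
Why: Williamson methylation of the remaining chelated phenol; the depside carbonyl is shielded by two ortho substituents and the phenoxide lies meta to the acyloxy group, so neither hydrolysis nor acyl migration should compete under anhydrous carbonate.

**Step 8**
Reactants: 12 benzyl 4-[(4-benzyloxy-2-methoxy-6-pentylbenzoyl)oxy]-2-methoxy-6-pentylbenzoate
Product: 13 4-O-demethylplanaic acid, 4-[(4-hydroxy-2-methoxy-6-pentylbenzoyl)oxy]-2-methoxy-6-pentylbenzoic acid
Conditions: H2 (1 atm), 10% Pd/C, EtOAc, rt
Reagents that add atoms: none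
Why: Catalytic hydrogenolysis should cleave the benzyl ester and the benzyl aryl ether in one operation under neutral conditions that leave the aryl ester, the methyl ethers and both arenes untouched.

**Compound list**

1 | dibenzyl malonate | O=C(CC(=O)OCc1ccccc1)OCc1ccccc1 | starting material
2 | (E)-non-3-en-2-one | CCCCC/C=C/C(C)=O | starting material
3 | dibenzyl 2-(2-oxononan-4-yl)malonate (Michael adduct, racemic, one enantiomer drawn, not isolated) | CCCCC[C@H](CC(C)=O)C(C(=O)OCc1ccccc1)C(=O)OCc1ccccc1 | intermediate
4 | benzyl (1RS,6SR)-2-hydroxy-4-oxo-6-pentylcyclohex-2-ene-1-carboxylate (trans, racemic, one enantiomer drawn) | CCCCC[C@@H]1CC(=O)C=C(O)[C@H]1C(=O)OCc1ccccc1 | intermediate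
5 | benzyl trans-3-bromo-2-hydroxy-4-oxo-6-pentylcyclohex-2-ene-1-carboxylate (racemic, one enantiomer drawn, not isolated) | CCCCC[C@@H]1CC(=O)C(Br)=C(O)[C@H]1C(=O)OCc1ccccc1 | intermediate
6 | benzyl 2,4-dihydroxy-6-pentylbenzoate | CCCCCc1cc(O)cc(O)c1C(=O)OCc1ccccc1 | intermediate
7 | benzyl 4-benzyloxy-2-hydroxy-6-pentylbenzoate | CCCCCc1cc(OCc2ccccc2)cc(O)c1C(=O)OCc1ccccc1 | intermediate
8 | benzyl 4-benzyloxy-2-methoxy-6-pentylbenzoate | CCCCCc1cc(OCc2ccccc2)cc(OC)c1C(=O)OCc1ccccc1 | intermediate
9 | 4-benzyloxy-2-methoxy-6-pentylbenzoic acid | CCCCCc1cc(OCc2ccccc2)cc(OC)c1C(=O)O | intermediate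
10 | 4-benzyloxy-2-methoxy-6-pentylbenzoic trifluoroacetic anhydride (not isolated) | CCCCCc1cc(OCc2ccccc2)cc(OC)c1C(=O)OC(=O)C(F)(F)F | intermediate
11 | benzyl 4-[(4-benzyloxy-2-methoxy-6-pentylbenzoyl)oxy]-2-hydroxy-6-pentylbenzoate | CCCCCc1cc(OC(=O)c2c(CCCCC)cc(OCc3ccccc3)cc2OC)cc(O)c1C(=O)OCc1ccccc1 | intermediate
12 | benzyl 4-[(4-benzyloxy-2-methoxy-6-pentylbenzoyl)oxy]-2-methoxy-6-pentylbenzoate | CCCCCc1cc(OC(=O)c2c(CCCCC)cc(OCc3ccccc3)cc2OC)cc(OC)c1C(=O)OCc1ccccc1 | intermediate
13 | 4-O-demethylplanaic acid, 4-[(4-hydroxy-2-methoxy-6-pentylbenzoyl)oxy]-2-methoxy-6-pentylbenzoic acid (achiral) | CCCCCc1cc(OC(=O)c2c(CCCCC)cc(O)cc2OC)cc(OC)c1C(=O)O | target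

**Step count**

Total: 8 steps. Longest linear sequence: 8 steps (steps 1 to 8; compound 6 is used twice, in step 3 and again in step 6).

**Steps most likely to fail, with fallbacks**

Step 2 (aromatisation). The HBr released may cleave the benzyl ester, after which the free acid would decarboxylate, or the resorcinol formed may be brominated on the ring. The fallback avoids halogen and acid and sets out from 4. Silylation of both enolisable carbonyls (TMSOTf, Et3N, CH2Cl2, 0 °C) should give benzyl 2,4-bis(trimethylsilyloxy)-6-pentylcyclohexa-1,3-diene-1-carboxylate F1; any dienol ether isomer would serve equally. Dehydrogenation of this cyclohexadiene with DDQ (dioxane, rt) should give benzyl 2,4-bis(trimethylsilyloxy)-6-pentylbenzoate F2, and dilute HCl in aqueous THF removes the silyl groups. The route is rejoined at 6.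

Step 7 (late methylation). The base may cleave or transfer the depside acyl group before the chelated phenol is alkylated, or alkylation may stall. The fallback installs the methyl ether on ring B before the ester bond is made and sets out from 8 (acid 9 is also used). Hydrogenolysis of 8 (H2, Pd/C, EtOAc) removes both benzyl groups and should give 4-hydroxy-2-methoxy-6-pentylbenzoic acid F3. Carboxylate-selective alkylation (BnBr, KHCO3, DMF, rt) then gives benzyl 4-hydroxy-2-methoxy-6-pentylbenzoate F4; bicarbonate ionises the acid but not the phenol. Coupling of F4 with 9 under the conditions of step 6 (again through 10) gives 12 directly, where the route is rejoined; 11 and step 7 are bypassed.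

Step 6 (depside coupling). The acylium-type electrophile may attack a ring carbon of the electron-rich resorcylate, acylate both hydroxyls, or the acid medium may erode the benzyl ether. The fallback replaces electrophile-driven acylation in acid by phenoxide-driven acylation in base and sets out from 9. Oxalyl chloride with catalytic DMF in CH2Cl2 should give 4-benzyloxy-2-methoxy-6-pentylbenzoyl chloride F5. F5 is added to 6 and K2CO3 in acetone, where only the more acidic 4-hydroxyl is ionised, and the route is rejoined at 11.

**Further compounds**

F1 | step 2 | benzyl 2,4-bis(trimethylsilyloxy)-6-pentylcyclohexa-1,3-diene-1-carboxylate (racemic, one enantiomer drawn) | CCCCC[C@@H]1CC(O[Si](C)(C)C)=CC(O[Si](C)(C)C)=C1C(=O)OCc1ccccc1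
F2 | step 2 | benzyl 2,4-bis(trimethylsilyloxy)-6-pentylbenzoate | CCCCCc1cc(O[Si](C)(C)C)cc(O[Si](C)(C)C)c1C(=O)OCc1ccccc1
F3 | step 7 | 4-hydroxy-2-methoxy-6-pentylbenzoic acid | CCCCCc1cc(O)cc(OC)c1C(=O)O
F4 | step 7 | benzyl 4-hydroxy-2-methoxy-6-pentylbenzoate | CCCCCc1cc(O)cc(OC)c1C(=O)OCc1ccccc1
F5 | step 6 | 4-benzyloxy-2-methoxy-6-pentylbenzoyl chloride | CCCCCc1cc(OCc2ccccc2)cc(OC)c1C(Cl)=O
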